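The chair asked the meeting for one figure about this flask that could be carried to the next reading.

    free monomer + initiator → living end + monomer in chains (k1 = 0.251 M⁻¹ s⁻¹)
    free monomer + living end → monomer in chains + living end, rate k2*[living end]*[free monomer] (k2 = 7.82 M⁻¹ s⁻¹)
    living end + transfer agent → dead chain (k3 = 1.33 M⁻¹ s⁻¹)
    initiator → spent initiator A (k4 = 1.65 × 10⁻⁵ s⁻¹)
    free monomer → uncatalysed product (k5 = 2.91 × 10⁻⁴ s⁻¹)
    2 initiator → spent initiator B (k6 = 49.4 M⁻¹ s⁻¹)

free monomer 0.11 M; transfer agent 3.30 mM; initiator 1.1 mM; time 3.0 min

- average number of monomer units in a chain (chains begun, living or dead) at 3.0 min
- part of the free monomer that has reacted at 3.0 min

- two of one species on the left: rate k times its square, two consumed each time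
- the average divides the monomer in chains by the number of chains begun, living and dead together
- run time (flask): 3.0 min

The first speaker argued that the order of the rate should be read from the living end: given its level, free monomer falls by a pseudo-first-order law, so the question was what fraction of the initiator charge ever becomes a living end. She reported that, with free monomer held at its charge, initiator begins chains at 0.0276 s⁻¹, while pairing at the start removes it at 0.109 s⁻¹, which is faster by a ratio of 3.94. But pairing fades as initiator falls. Integrating the two losses, she defined the chain yield, the fraction of the initiator charge that begins a chain, as the natural logarithm of one plus that ratio, divided by the ratio: 40.6%. The slow unimolecular loss of initiator, with a half-life of 12 h, was set aside.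

The second speaker let these living ends die by transfer, with a half-life of 2.6 min at the transfer agent's charge, and added the uncatalysed loss. That gave a summed exponent of 0.487, so a conversion of 38.5% and a length of 84.8. The secretary minuted that this starts the chains together at time zero, which leans high: with free monomer at its charge and pairing faded, initiator has a lifetime of 36.2 s, shorter than the run but not negligible.

The forecast gave 82 and 37%, holding that “Initiator self-destruction dominates at the start”.

The flask gives 79.3 units per chain and 35.7% reacted, 2.8 percentage points below the reckoned conversion. At 3.00 min, monomer in chains stands at 31.5% of the free monomer charged; that amount, over the chain yield of the initiator charge, gives 77.7 units per chain. The same flask read at 8.00 min holds 48.3% in chains, and the chain yield turns this into 119 units, where the reading stands at 120.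

The rate constants are those of an exercise; no experiment stands behind them.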